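**Retrosynthetic overview**

1. Calyxin H (25) ⇐ tris-silyl ether 24 by fluoride. Numbering: heptanoid C-1 is the CH2 next to phenyl and C-7 the methine carrying rings A and C; in ring A, C-1' bears the cinnamoyl group, C-2' and C-4' bear OH, C-3' bears C-7 and C-6' bears OMe.
2. The route rests on ring A being a phloroglucinol in which C-3' lies between the phenolic carbons C-2' and C-4' (a C-substituted malonyl unit), while C-5'–C-6'(OMe)–C-1'(C=O) is the methyl enol ether of a cinnamoylacetone. Ring A, the only ring formed, is cut at C-4'–C-5' and C-1'–C-2' into malonyl dichloride 15 and silyl dienol ether 22 ([3+3] double C-acylation).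
3. 15 ⇐ malonate 12 ⇐ cross-metathesis (C-5=C-6) of branched malonate 7 (C-7 from iridium-catalysed allylic alkylation of dimethyl malonate) with silyl ether 11 (C-3 from catalytic asymmetric allylation of 3-phenylpropanal).
4. 22 ⇐ dienone 20 ⇐ aldol condensation of (E)-4-methoxypent-3-en-2-one with 4-(triisopropylsilyloxy)benzaldehyde 2, which also supplies ring C.

Key step: step 14

Assumption: the senses of induction quoted for the iridium–phosphoramidite and BINOL–titanium catalysts follow their usual models; if either delivers the antipode, the enantiomeric ligand is used.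

**Route**

Step 1
Reactants: 1 4-hydroxybenzaldehyde
Product: 2 4-(triisopropylsilyloxy)benzaldehyde
Conditions: TIPSCl, imidazole, DMF, 23 °C
Reagents that add atoms: triisopropylsilyl chloride, CC(C)[Si](Cl)(C(C)C)C(C)C
Why: Imidazole-mediated silyl ether formation; the bulky aryl triisopropylsilyl ether should survive the hydride, amide-base, metathesis and acyl chloride steps and falls to fluoride at the end.

Step 2
Reactants: 2 4-(triisopropylsilyloxy)benzaldehyde
Product: 3 ethyl (2E)-3-[4-(triisopropylsilyloxy)phenyl]prop-2-enoate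
Conditions: (EtO)2P(O)CH2CO2Et, NaH, THF, 0 → 23 °C
Reagents that add atoms: triethyl phosphonoacetate, CCOC(=O)CP(=O)(OCC)OCC
Why: Horner–Wadsworth–Emmons olefination with a stabilised phosphonate anion should give the E-cinnamate.

Step 3
Reactants: 3 ethyl (2E)-3-[4-(triisopropylsilyloxy)phenyl]prop-2-enoate
Product: 4 (2E)-3-[4-(triisopropylsilyloxy)phenyl]prop-2-en-1-ol
Conditions: iBu2AlH, CH2Cl2, −78 °C; aq. potassium sodium tartrate
Reagents that add atoms: none
Why: 1,2-Reduction of the unsaturated ester by the aluminium hydride at low temperature should give the allylic alcohol without touching the alkene or the silyl ether.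

Step 4
Reactants: 4 (2E)-3-[4-(triisopropylsilyloxy)phenyl]prop-2-en-1-ol
Product: 5 methyl (2E)-3-[4-(triisopropylsilyloxy)phenyl]prop-2-en-1-yl carbonate
Conditions: ClCO2Me, pyridine, CH2Cl2, 0 °C
Reagents that add atoms: methyl chloroformate, COC(=O)Cl
Why: O-Acylation to the allylic carbonate installs a leaving group that ionises on iridium and releases methoxide as the internal base for the next step.

Step 5
Reactants: 5 methyl (2E)-3-[4-(triisopropylsilyloxy)phenyl]prop-2-en-1-yl carbonate; 6 dimethyl malonate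
Product: 7 dimethyl 2-{(1R)-1-[4-(triisopropylsilyloxy)phenyl]prop-2-en-1-yl}malonate
Conditions: [Ir(cod)Cl]2 (2 mol%), (Sa,Sc,Sc)-(1,1'-binaphthalene-2,2'-diyl) N,N-bis(1-phenylethyl)phosphoramidite (4 mol%), 1,5,7-triazabicyclo[4.4.0]dec-5-ene (8 mol%), THF, 23 °C
Reagents that add atoms: none
Why: Iridium-catalysed asymmetric allylic alkylation (Tsuji–Trost type): the cyclometalated iridium–phosphoramidite complex should direct the malonate to the aryl-bearing allyl terminus, and the ligand configuration sets the new stereocentre as R (this becomes 7S of the target once ring A outranks ring C).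

Step 6
Reactants: 8 3-phenylpropanal
Product: 10 (3S)-1-phenylhex-5-en-3-ol, via stannyl ether 9 (not isolated)
Conditions: (R)-1,1'-bi-2-naphthol (20 mol%), Ti(OiPr)4 (10 mol%), 4 Å MS, CH2=CHCH2SnBu3, CH2Cl2, −20 °C; aq. NaHCO3
Reagents that add atoms: allyltributylstannane, C=CC[Sn](CCCC)(CCCC)CCCC
Why: Keck asymmetric allylation: the chiral binaphtholate–titanium Lewis acid shields one aldehyde face so that allyl transfer to the Re face should give the (S)-carbinol, which is C-3 of the target.

Step 7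
Reactants: 10 (3S)-1-phenylhex-5-en-3-ol
Product: 11 tert-butyldimethyl{[(3S)-1-phenylhex-5-en-3-yl]oxy}silane
Conditions: TBSCl, imidazole, DMF, 23 °C
Reagents that add atoms: tert-butyldimethylsilyl chloride, CC(C)(C)[Si](C)(C)Cl
Why: Silyl ether formation masks the carbinol through metathesis, ester cleavage and acyl chloride chemistry without affecting the stereocentre.

Step 8
Reactants: 7 dimethyl 2-{(1R)-1-[4-(triisopropylsilyloxy)phenyl]prop-2-en-1-yl}malonate; 11 tert-butyldimethyl{[(3S)-1-phenylhex-5-en-3-yl]oxy}silane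
Product: 12 dimethyl 2-{(1R,2E,5S)-5-(tert-butyldimethylsilyloxy)-7-phenyl-1-[4-(triisopropylsilyloxy)phenyl]hept-2-en-1-yl}malonate
Conditions: [1,3-bis(2,4,6-trimethylphenyl)imidazolidin-2-ylidene]dichloro(2-isopropoxybenzylidene)ruthenium (second-generation Hoveyda–Grubbs catalyst, 5 mol%), 11 (3 equiv), CH2Cl2, 40 °C
Reagents that add atoms: none
Why: Olefin cross-metathesis between the allylically branched olefin 7, which homodimerises slowly, and an excess of the unhindered olefin 11 should give the E-alkene under thermodynamic control without touching either stereocentre.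

Step 9
Reactants: 12 dimethyl 2-{(1R,2E,5S)-5-(tert-butyldimethylsilyloxy)-7-phenyl-1-[4-(triisopropylsilyloxy)phenyl]hept-2-en-1-yl}malonate
Product: 14 2-{(1R,2E,5S)-5-(tert-butyldimethylsilyloxy)-7-phenyl-1-[4-(triisopropylsilyloxy)phenyl]hept-2-en-1-yl}malonic acid, via bis(trimethylstannyl) ester 13 (not isolated)
Conditions: Me3SnOH (8 equiv), ClCH2CH2Cl, 80 °C; then 5% aq. HCl wash
Reagents that add atoms: trimethyltin hydroxide, C[Sn](C)(C)O
Why: Tin-hydroxide-mediated methyl ester hydrolysis proceeds without free hydroxide, so both esters should be cleaved while the aryl and alkyl silyl ethers and the non-enolisable C-7 centre are spared.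

Step 10
Reactants: 14 2-{(1R,2E,5S)-5-(tert-butyldimethylsilyloxy)-7-phenyl-1-[4-(triisopropylsilyloxy)phenyl]hept-2-en-1-yl}malonic acid
Product: 15 2-{(1R,2E,5S)-5-(tert-butyldimethylsilyloxy)-7-phenyl-1-[4-(triisopropylsilyloxy)phenyl]hept-2-en-1-yl}malonyl dichloride
Conditions: (COCl)2, DMF (cat.), CH2Cl2, 0 → 23 °C; evaporate, use crude
Reagents that add atoms: oxalyl chloride, O=C(Cl)C(=O)Cl
Why: Acid chloride formation through the catalytic chloroiminium (Vilsmeier-type) intermediate gives only volatile by-products, and monosubstituted malonyl dichlorides are stable enough to be concentrated and used directly.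

Step 11
Reactants: 16 (3E)-4-methoxypent-3-en-2-one; 2 4-(triisopropylsilyloxy)benzaldehyde
Product: 18 (4E)-1-hydroxy-5-methoxy-1-[4-(triisopropylsilyloxy)phenyl]hex-4-en-3-one (racemic), via lithium enolate 17 (not isolated)
Conditions: LiN(iPr)2, THF, −78 °C; then 2; aq. NH4Cl
Reagents that add atoms: none
Why: Directed aldol addition: kinetic deprotonation of the β-methoxy enone at its acetyl methyl gives the cross-conjugated enolate, which adds to the non-enolisable aldehyde; the racemic carbinol centre is removed in step 12.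

Step 12
Reactants: 18 (4E)-1-hydroxy-5-methoxy-1-[4-(triisopropylsilyloxy)phenyl]hex-4-en-3-one
Product: 20 (1E,4E)-5-methoxy-1-[4-(triisopropylsilyloxy)phenyl]hexa-1,4-dien-3-one, via mesylate 19 (not isolated)
Conditions: MsCl, Et3N, CH2Cl2, 0 °C; then DBU, 23 °C
Reagents that add atoms: none
Why: Mesylation followed by E1cB elimination should give the aryl-conjugated E-enone, and the vinylogous ester tolerates the non-nucleophilic amine bases.

Step 13
Reactants: 20 (1E,4E)-5-methoxy-1-[4-(triisopropylsilyloxy)phenyl]hexa-1,4-dien-3-one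
Product: 22 trimethyl{[(1E,3Z)-5-methoxy-1-[4-(triisopropylsilyloxy)phenyl]hexa-1,3,5-trien-3-yl]oxy}silane, via lithium dienolate 21 (not isolated)
Conditions: LiN(SiMe3)2, THF, −78 °C; then Me3SiCl, −78 → 0 °C; pentane, filter, use crude
Reagents that add atoms: chlorotrimethylsilane, C[Si](C)(C)Cl
Why: γ-Deprotonation and O-silylation of a vinylogous ester (the ketone counterpart of making 1,3-dimethoxy-1-silyloxybutadienes from 3-methoxycrotonates): with no α'-hydrogen available the amide base removes a proton from the C-6 methyl cis to the carbonyl, and the silyl chloride traps the extended enolate on oxygen as the (3Z) dienol ether.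

Step 14
Reactants: 15 2-{(1R,2E,5S)-5-(tert-butyldimethylsilyloxy)-7-phenyl-1-[4-(triisopropylsilyloxy)phenyl]hept-2-en-1-yl}malonyl dichloride; 22 trimethyl{[(1E,3Z)-5-methoxy-1-[4-(triisopropylsilyloxy)phenyl]hexa-1,3,5-trien-3-yl]oxy}silane
Product: 24 (2E)-1-{3-[(1S,2E,5S)-5-(tert-butyldimethylsilyloxy)-7-phenyl-1-(4-triisopropylsilyloxyphenyl)hept-2-en-1-yl]-2,4-dihydroxy-6-methoxyphenyl}-3-(4-triisopropylsilyloxyphenyl)prop-2-en-1-one, via keto acid chloride 23 (not isolated)
Conditions: 22 added over 2 h to 15, CH2Cl2 (0.02 M), −78 °C; then 2,6-di-tert-butyl-4-methylpyridine (1.2 equiv), −78 → 23 °C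
Reagents that add atoms: none
Why: Proposed new method: the terminal methylene of the 2-methoxy-4-silyloxy diene 22 (future C-5') C-acylates one COCl of 15 with loss of Me3SiCl to give the β-keto acid chloride 23, whose C-4' ketone enolises toward C-5' so that C-1' becomes the nucleophilic terminus of a 1,3-dioxygenated diene; C-1' then bonds to the second acyl carbon (C-2'), either by direct acylation or, after loss of HCl to the acylketene, by 6π-electrocyclisation of the dienylketene, and the resulting cyclohexadienone tautomerises to the arene. The closest known reaction types are the cyclocondensation of enol ethers and silyl enol ethers with malonyl dichloride (C,O-diacylation to 4-hydroxy-2-pyranones or C,C-diacylation to 5-alkoxyresorcinols), [3+3] cyclisations of 1,3-bis(silyloxy)dienes with 1,3-dielectrophiles, biomimetic Claisen cyclisation of poly-β-carbonyl chains to acylphloroglucinols, and dienylketene benzannulation. Ring A closes in a 6-(enolendo)-exo-trig mode through the C-1'–C-2' bond, the C-4'–C-5' bond having been formed intermolecularly. No stereocentre is created, and C-7, which carries no enolisable hydrogen, should keep the configuration set in step 5 because the only base present is a hindered pyridine. The step needs C- over O-closure and a 1:1 union: the carbonyl oxygens could only close four- or eight-membered rings, the one oxygen placed for a six-membered ring is the C-6' methyl ether, which would have to lose MeCl, and either order of the two C-acylations leads to the same ring. Slow addition of 22 to 15 at high dilution should keep a second diene from reaching 23 before it cyclises.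

Step 15
Reactants: 24 tris-silyl ether of calyxin H
Product: 25 calyxin H, (2E)-1-{2,4-dihydroxy-3-[(1S,2E,5S)-5-hydroxy-1-(4-hydroxyphenyl)-7-phenylhept-2-en-1-yl]-6-methoxyphenyl}-3-(4-hydroxyphenyl)prop-2-en-1-one
Conditions: Bu4NF, AcOH, THF, 0 → 23 °C
Reagents that add atoms: none
Why: Fluoride-driven desilylation (Si–F bond formation) should remove all three silyl groups, and acetic acid buffering keeps the phenoxide concentration low so that the 2'-hydroxychalcone does not close to a flavanone and no stereocentre or alkene is disturbed.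

**Compound list**

1 | 4-hydroxybenzaldehyde | O=Cc1ccc(O)cc1 | starting material
2 | 4-(triisopropylsilyloxy)benzaldehyde | O=Cc1ccc(O[Si](C(C)C)(C(C)C)C(C)C)cc1 | intermediate
3 | ethyl (2E)-3-[4-(triisopropylsilyloxy)phenyl]prop-2-enoate | CCOC(=O)/C=C/c1ccc(O[Si](C(C)C)(C(C)C)C(C)C)cc1 | intermediate
4 | (2E)-3-[4-(triisopropylsilyloxy)phenyl]prop-2-en-1-ol | OC/C=C/c1ccc(O[Si](C(C)C)(C(C)C)C(C)C)cc1 | intermediate
5 | methyl (2E)-3-[4-(triisopropylsilyloxy)phenyl]prop-2-en-1-yl carbonate | COC(=O)OC/C=C/c1ccc(O[Si](C(C)C)(C(C)C)C(C)C)cc1 | intermediate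
6 | dimethyl malonate | COC(=O)CC(=O)OC | starting material
7 | dimethyl 2-{(1R)-1-[4-(triisopropylsilyloxy)phenyl]prop-2-en-1-yl}malonate | COC(=O)C(C(=O)OC)[C@@H](C=C)c1ccc(O[Si](C(C)C)(C(C)C)C(C)C)cc1 | intermediate
8 | 3-phenylpropanal | O=CCCc1ccccc1 | starting material
9 | tributyl{[(3S)-1-phenylhex-5-en-3-yl]oxy}stannane (stannyl ether, not isolated) | C=CC[C@@H](O[Sn](CCCC)(CCCC)CCCC)CCc1ccccc1 | intermediate
10 | (3S)-1-phenylhex-5-en-3-ol | C=CC[C@@H](O)CCc1ccccc1 | intermediate
11 | tert-butyldimethyl{[(3S)-1-phenylhex-5-en-3-yl]oxy}silane | C=CC[C@@H](O[Si](C)(C)C(C)(C)C)CCc1ccccc1 | intermediate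
12 | dimethyl 2-{(1R,2E,5S)-5-(tert-butyldimethylsilyloxy)-7-phenyl-1-[4-(triisopropylsilyloxy)phenyl]hept-2-en-1-yl}malonate | COC(=O)C(C(=O)OC)[C@@H](/C=C/C[C@@H](O[Si](C)(C)C(C)(C)C)CCc1ccccc1)c1ccc(O[Si](C(C)C)(C(C)C)C(C)C)cc1 | intermediate
13 | bis(trimethylstannyl) 2-{(1R,2E,5S)-5-(tert-butyldimethylsilyloxy)-7-phenyl-1-[4-(triisopropylsilyloxy)phenyl]hept-2-en-1-yl}malonate (not isolated) | C[Sn](C)(C)OC(=O)C(C(=O)O[Sn](C)(C)C)[C@@H](/C=C/C[C@@H](O[Si](C)(C)C(C)(C)C)CCc1ccccc1)c1ccc(O[Si](C(C)C)(C(C)C)C(C)C)cc1 | intermediate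
14 | 2-{(1R,2E,5S)-5-(tert-butyldimethylsilyloxy)-7-phenyl-1-[4-(triisopropylsilyloxy)phenyl]hept-2-en-1-yl}malonic acid | OC(=O)C(C(=O)O)[C@@H](/C=C/C[C@@H](O[Si](C)(C)C(C)(C)C)CCc1ccccc1)c1ccc(O[Si](C(C)C)(C(C)C)C(C)C)cc1 | intermediate
15 | 2-{(1R,2E,5S)-5-(tert-butyldimethylsilyloxy)-7-phenyl-1-[4-(triisopropylsilyloxy)phenyl]hept-2-en-1-yl}malonyl dichloride | O=C(Cl)C(C(=O)Cl)[C@@H](/C=C/C[C@@H](O[Si](C)(C)C(C)(C)C)CCc1ccccc1)c1ccc(O[Si](C(C)C)(C(C)C)C(C)C)cc1 | intermediate
16 | (3E)-4-methoxypent-3-en-2-one | CO/C(C)=C/C(C)=O | starting material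
17 | lithium (3E)-4-methoxypenta-1,3-dien-2-olate (not isolated) | [Li+].CO/C(C)=C/C([O-])=C | intermediate
18 | (4E)-1-hydroxy-5-methoxy-1-[4-(triisopropylsilyloxy)phenyl]hex-4-en-3-one (racemic) | CO/C(C)=C/C(=O)CC(O)c1ccc(O[Si](C(C)C)(C(C)C)C(C)C)cc1 | intermediate
19 | (4E)-5-methoxy-3-oxo-1-[4-(triisopropylsilyloxy)phenyl]hex-4-en-1-yl methanesulfonate (racemic, not isolated) | CO/C(C)=C/C(=O)CC(OS(C)(=O)=O)c1ccc(O[Si](C(C)C)(C(C)C)C(C)C)cc1 | intermediate
20 | (1E,4E)-5-methoxy-1-[4-(triisopropylsilyloxy)phenyl]hexa-1,4-dien-3-one | CO/C(C)=C/C(=O)/C=C/c1ccc(O[Si](C(C)C)(C(C)C)C(C)C)cc1 | intermediate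
21 | lithium (1E,3Z)-5-methoxy-1-[4-(triisopropylsilyloxy)phenyl]hexa-1,3,5-trien-3-olate (not isolated) | [Li+].[O-]/C(=C\C(OC)=C)/C=C/c1ccc(O[Si](C(C)C)(C(C)C)C(C)C)cc1 | intermediate
22 | trimethyl{[(1E,3Z)-5-methoxy-1-[4-(triisopropylsilyloxy)phenyl]hexa-1,3,5-trien-3-yl]oxy}silane | C=C(OC)/C=C(\O[Si](C)(C)C)/C=C/c1ccc(O[Si](C(C)C)(C(C)C)C(C)C)cc1 | intermediate
23 | (5E,8E)-2-{(1R,2E,5S)-5-(tert-butyldimethylsilyloxy)-7-phenyl-1-[4-(triisopropylsilyloxy)phenyl]hept-2-en-1-yl}-5-methoxy-3,7-dioxo-9-[4-(triisopropylsilyloxy)phenyl]nona-5,8-dienoyl chloride (epimers at C-2, not isolated) | O=C(Cl)C(C(=O)C\C(OC)=C/C(=O)/C=C/c1ccc(O[Si](C(C)C)(C(C)C)C(C)C)cc1)[C@@H](/C=C/C[C@@H](O[Si](C)(C)C(C)(C)C)CCc1ccccc1)c1ccc(O[Si](C(C)C)(C(C)C)C(C)C)cc1 | intermediate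
24 | (2E)-1-{3-[(1S,2E,5S)-5-(tert-butyldimethylsilyloxy)-7-phenyl-1-(4-triisopropylsilyloxyphenyl)hept-2-en-1-yl]-2,4-dihydroxy-6-methoxyphenyl}-3-(4-triisopropylsilyloxyphenyl)prop-2-en-1-one | COc1cc(O)c([C@@H](/C=C/C[C@@H](O[Si](C)(C)C(C)(C)C)CCc2ccccc2)c2ccc(O[Si](C(C)C)(C(C)C)C(C)C)cc2)c(O)c1C(=O)/C=C/c1ccc(O[Si](C(C)C)(C(C)C)C(C)C)cc1 | intermediate
25 | calyxin H, (2E)-1-{2,4-dihydroxy-3-[(1S,2E,5S)-5-hydroxy-1-(4-hydroxyphenyl)-7-phenylhept-2-en-1-yl]-6-methoxyphenyl}-3-(4-hydroxyphenyl)prop-2-en-1-one | COc1cc(O)c([C@@H](/C=C/C[C@@H](O)CCc2ccccc2)c2ccc(O)cc2)c(O)c1C(=O)/C=C/c1ccc(O)cc1 | target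

**Step count and risks**

Total: 15 steps. Longest linear sequence: 10 steps (steps 1, 2, 3, 4, 5, 8, 9, 10, 14, 15).

Steps most likely to fail:

First, step 14. The mono-acylated intermediate may oligomerise with a second diene, close through the C-6' ether oxygen with loss of MeCl to a pyranone, or lose its acid chloride by ketene dimerisation before the second C–C bond forms. The fallback separates the two bond formations and uses only known reaction types. It sets out from diester 12. Mono-saponification (KOH, 1.0 equiv, THF/MeOH, 0 °C) should give the malonic half-ester F1, and oxalyl chloride with catalytic DMF the ester acid chloride F2. C-Acylation of dienol ether 22 at its terminal carbon (CH2Cl2, −78 → 23 °C), the established reaction of 1,3-dioxygenated silyloxydienes with acid chlorides, should then give the open-chain keto ester F3. Treatment of F3 with LiN(SiMe3)2 (3 equiv, THF, −78 → 0 °C) should effect the Claisen (Dieckmann-type) cyclisation of the extended enolate through C-1' onto the ester carbon, with loss of methanol and aromatisation. The fallback comes back to the route at tris-silyl ether 24.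

Second, step 9. The second ester may hydrolyse only sluggishly, the half-acid may decarboxylate on prolonged heating, or the aryl silyl ether may be lost. The fallback sets out from carbonate 5 and changes the ester and its mode of cleavage. The allylic alkylation of step 5 run with di-tert-butyl malonate in place of 6 should give the di-tert-butyl (R)-branched malonate F4, and cross-metathesis with 11 as in step 8 the di-tert-butyl heptenylmalonate F5. Me3SiOTf with 2,6-lutidine (CH2Cl2, 0 °C) should then remove both tert-butyl groups as isobutene without base or heat, giving the bis(trimethylsilyl) ester F6, which hydrolyses on aqueous work-up. The fallback comes back to the route at diacid 14.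

Third, step 13. The amide base or the dienolate may add in conjugate fashion to the cross-conjugated dienone, and the trimethylsilyl dienol ether may hydrolyse during handling. The fallback sets out from dienone 20 and replaces irreversible deprotonation by soft enolisation. tBuMe2SiOTf with Et3N (Et2O, 0 °C) should silylate the vinylogous ester carbonyl, after which the amine removes a proton from the C-6 methyl to give the tert-butyldimethylsilyl dienol ether F7, which is robust enough for chromatography on deactivated silica. F7 takes the place of 22 in step 14, with tBuMe2SiCl leaving instead of Me3SiCl, and the fallback comes back to the route at tris-silyl ether 24.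

**Further compounds**

F1 | step 14 | 3-methoxy-3-oxo-2-{(1R,2E,5S)-5-(tert-butyldimethylsilyloxy)-7-phenyl-1-[4-(triisopropylsilyloxy)phenyl]hept-2-en-1-yl}propanoic acid (epimers at C-2) | COC(=O)C(C(=O)O)[C@@H](/C=C/C[C@@H](O[Si](C)(C)C(C)(C)C)CCc1ccccc1)c1ccc(O[Si](C(C)C)(C(C)C)C(C)C)cc1
F2 | step 14 | methyl 3-chloro-3-oxo-2-{(1R,2E,5S)-5-(tert-butyldimethylsilyloxy)-7-phenyl-1-[4-(triisopropylsilyloxy)phenyl]hept-2-en-1-yl}propanoate (epimers at C-2) | COC(=O)C(C(=O)Cl)[C@@H](/C=C/C[C@@H](O[Si](C)(C)C(C)(C)C)CCc1ccccc1)c1ccc(O[Si](C(C)C)(C(C)C)C(C)C)cc1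
F3 | step 14 | methyl (5E,8E)-2-{(1R,2E,5S)-5-(tert-butyldimethylsilyloxy)-7-phenyl-1-[4-(triisopropylsilyloxy)phenyl]hept-2-en-1-yl}-5-methoxy-3,7-dioxo-9-[4-(triisopropylsilyloxy)phenyl]nona-5,8-dienoate (epimers at C-2) | COC(=O)C(C(=O)C\C(OC)=C/C(=O)/C=C/c1ccc(O[Si](C(C)C)(C(C)C)C(C)C)cc1)[C@@H](/C=C/C[C@@H](O[Si](C)(C)C(C)(C)C)CCc1ccccc1)c1ccc(O[Si](C(C)C)(C(C)C)C(C)C)cc1
F4 | step 9 | di-tert-butyl 2-{(1R)-1-[4-(triisopropylsilyloxy)phenyl]prop-2-en-1-yl}malonate | CC(C)(C)OC(=O)C(C(=O)OC(C)(C)C)[C@@H](C=C)c1ccc(O[Si](C(C)C)(C(C)C)C(C)C)cc1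
F5 | step 9 | di-tert-butyl 2-{(1R,2E,5S)-5-(tert-butyldimethylsilyloxy)-7-phenyl-1-[4-(triisopropylsilyloxy)phenyl]hept-2-en-1-yl}malonate | CC(C)(C)OC(=O)C(C(=O)OC(C)(C)C)[C@@H](/C=C/C[C@@H](O[Si](C)(C)C(C)(C)C)CCc1ccccc1)c1ccc(O[Si](C(C)C)(C(C)C)C(C)C)cc1
F6 | step 9 | bis(trimethylsilyl) 2-{(1R,2E,5S)-5-(tert-butyldimethylsilyloxy)-7-phenyl-1-[4-(triisopropylsilyloxy)phenyl]hept-2-en-1-yl}malonate | C[Si](C)(C)OC(=O)C(C(=O)O[Si](C)(C)C)[C@@H](/C=C/C[C@@H](O[Si](C)(C)C(C)(C)C)CCc1ccccc1)c1ccc(O[Si](C(C)C)(C(C)C)C(C)C)cc1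
F7 | step 13 | tert-butyl{[(1E,3Z)-5-methoxy-1-[4-(triisopropylsilyloxy)phenyl]hexa-1,3,5-trien-3-yl]oxy}dimethylsilane | C=C(OC)/C=C(\O[Si](C)(C)C(C)(C)C)/C=C/c1ccc(O[Si](C(C)C)(C(C)C)C(C)C)cc1
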